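**Retrosynthetic overview**
- Last step: the ester C–O bond and the cinnamate C=C are made together. (R)-Marmin, Ph3P=C=C=O and 4-O-geranyl-2,4-dihydroxybenzaldehyde are joined by alcohol addition followed by an E-selective Wittig reaction.
- The (R)-carbinol C6' comes from an oxazaborolidine-catalysed reduction of the 6'-ketone. The aryl allyl ether comes from a Mitsunobu reaction with umbelliferone.
- Key bond C3'–C4': a cobalt homoenolate (ketone β-carbon used as the nucleophile) adds syn across but-2-yn-1-ol. C3' and C4' are both latent electrophilic carbons (1,4-relation C3'/C6'), and the addition also sets the E-trisubstituted alkene.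
- The homoenolate precursor is a cyclopropanol made by Kulinkovich reaction of methyl 2-hydroxyisobutyrate.
- Rings: the coumarin and the benzene ring are bought. The only ring built is the cyclopropane (step 1), and it is opened again in step 2.

Assumption: the single stereocentre is C6' of the marmin unit and is R by CIP analysis of the given SMILES. Primed locants run from the OCH2 on the coumarin oxygen (C1') to the C(CH3)2OH carbon (C7').

**Step 1**
Reactants: 1 methyl 2-hydroxy-2-methylpropanoate
Product: 2 1-(2-hydroxypropan-2-yl)cyclopropan-1-ol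
Conditions: EtMgBr (3.6 equiv), Ti(OiPr)4 (20 mol %), THF, 0 °C to rt; aq NH4Cl
Reagents that add atoms: ethylmagnesium bromide, CC[Mg]Br
Why: Kulinkovich cyclopropanation, in which the first equivalent of EtMgBr masks the free OH as its magnesium alkoxide and the titanacyclopropane formed from two more equivalents adds twice to the ester carbonyl as a 1,2-dicarbanion (α-hydroxy esters are known substrates); no stereocentre is formed.

**Step 2 (key step)**
Reactants: 2 1-(2-hydroxypropan-2-yl)cyclopropan-1-ol (1.5 equiv); 3 but-2-yn-1-ol
Product: 4 (6E)-2,8-dihydroxy-2,6-dimethyloct-6-en-3-one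
Conditions: CoBr2 (10 mol %), dppp (10 mol %), Zn dust (20 mol %), DABCO (50 mol %), DMSO, 80 °C
Reagents that add atoms: none
Why: Proposed new method: zinc-reduced CoBr2/diphosphine forms a low-valent cobalt cyclopropoxide of 2 whose strained ring opens by β-carbon elimination to a cobalt homoenolate (the normally electrophilic ketone β-carbon now acts as the nucleophile); syn-carbocobaltation of 3 should place the new C–C bond on the methyl-bearing alkyne carbon, because that carbon carries the smaller substituent and the metal then sits next to the inductively stabilising CH2OH; stereoretentive protodemetalation by the O–H of another molecule of 2 leaves the chain trans to CH2OH (E) and turns the catalyst over, DMSO and the bulky C(CH3)2OH group disfavouring the competing ring closure to a cyclopentenol; the closest known reaction type is the cobalt-diphosphine-catalysed ring-opening hydroalkylation of internal alkynes with 1-substituted cyclopropanols to β-alkenyl ketones.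

**Step 3**
Reactants: 4 (6E)-2,8-dihydroxy-2,6-dimethyloct-6-en-3-one; 5 7-hydroxycoumarin (umbelliferone)
Product: 6 7-{[(2E)-7-hydroxy-3,7-dimethyl-6-oxooct-2-en-1-yl]oxy}-2H-chromen-2-one
Conditions: PPh3, DIAD, THF, 0 °C to rt
Reagents that add atoms: none
Why: Mitsunobu etherification, in which only the primary allylic OH is activated (the tertiary OH is inert) and the acidic phenol 5 (pKa about 8) displaces it by SN2 without allylic transposition or E/Z loss, as in the known geraniol to auraptene case.

**Step 4**
Reactants: 6 7-{[(2E)-7-hydroxy-3,7-dimethyl-6-oxooct-2-en-1-yl]oxy}-2H-chromen-2-one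
Product: 7 (R)-marmin = 7-{[(2E,6R)-6,7-dihydroxy-3,7-dimethyloct-2-en-1-yl]oxy}-2H-chromen-2-one
Conditions: (S)-Me-CBS = (S)-1-methyl-3,3-diphenyltetrahydro-1H,3H-pyrrolo[1,2-c][1,3,2]oxazaborole (20 mol %), catecholborane (2.5 equiv), toluene, −78 to −40 °C; MeOH, then aq NaHCO3; one recrystallisation from EtOAc/hexane
Reagents that add atoms: none
Why: Corey–Bakshi–Shibata reduction, in which the ketone binds the catalyst boron with the bulky C(CH3)2O–B group pointing away, so hydride is delivered in the same sense as pinacolone to (R)-3,3-dimethylbutan-2-ol with the S catalyst and sets 6'R; catecholborane leaves the alkene and the lactone untouched at these temperatures, and crystalline marmin allows the ee to be raised.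

**Step 5**
Reactants: 8 2,4-dihydroxybenzaldehyde; 9 geranyl bromide = (2E)-1-bromo-3,7-dimethylocta-2,6-diene
Product: 10 4-{[(2E)-3,7-dimethylocta-2,6-dien-1-yl]oxy}-2-hydroxybenzaldehyde
Conditions: K2CO3 (1.1 equiv), acetone, 40 °C
Reagents that add atoms: none
Why: Williamson ether synthesis, in which the 2-OH is held in a hydrogen bond to the aldehyde, so the weak base alkylates the more acidic and freer 4-OH by SN2 with the E-allyl geometry kept.

**Step 6**
Reactants: 7 (R)-marmin (1.05 equiv); 11 (triphenylphosphoranylidene)ketene (Bestmann ylide, 1.0 equiv); 10 4-{[(2E)-3,7-dimethylocta-2,6-dien-1-yl]oxy}-2-hydroxybenzaldehyde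
Product: 13 target CNP0360403.1 = (3R,6E)-2-hydroxy-2,6-dimethyl-8-[(2-oxo-2H-chromen-7-yl)oxy]oct-6-en-3-yl (2E)-3-(4-{[(2E)-3,7-dimethylocta-2,6-dien-1-yl]oxy}-2-hydroxyphenyl)prop-2-enoate, via phosphorane ester 12 (not isolated)
Conditions: 7 + 11, toluene, 100 °C, 6 h; cool, add 10, rt to 40 °C, 16 h, in the dark
Reagents that add atoms: none
Why: Bestmann-ylide linchpin (alcohol addition to the cumulated ylide, then Wittig olefination), in which the secondary OH adds much faster than the tertiary OH, the C6'–O bond is never broken so R is retained, the stabilised ylide 12 olefinates the salicylaldehyde E-selectively without phenol protection, and the E geometry keeps the free ortho-phenol from lactonising; 11 is kept limiting and fully consumed before 10 is added so that it cannot turn 10 into a coumarin.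

**Compound list**
1 | methyl 2-hydroxy-2-methylpropanoate | COC(=O)C(C)(C)O | starting material
2 | 1-(2-hydroxypropan-2-yl)cyclopropan-1-ol | CC(C)(O)C1(O)CC1 | intermediate
3 | but-2-yn-1-ol | CC#CCO | starting material
4 | (6E)-2,8-dihydroxy-2,6-dimethyloct-6-en-3-one | CC(C)(O)C(=O)CC/C(C)=C/CO | intermediate
5 | 7-hydroxycoumarin (umbelliferone) | Oc1ccc2ccc(=O)oc2c1 | starting material
6 | 7-{[(2E)-7-hydroxy-3,7-dimethyl-6-oxooct-2-en-1-yl]oxy}-2H-chromen-2-one | CC(C)(O)C(=O)CC/C(C)=C/COc1ccc2ccc(=O)oc2c1 | intermediate
7 | (R)-marmin | O[C@H](CC/C(C)=C/COc1ccc2ccc(=O)oc2c1)C(C)(C)O | intermediate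
8 | 2,4-dihydroxybenzaldehyde | O=Cc1ccc(O)cc1O | starting material
9 | geranyl bromide | CC(C)=CCC/C(C)=C/CBr | starting material
10 | 4-geranyloxy-2-hydroxybenzaldehyde | CC(C)=CCC/C(C)=C/COc1ccc(C=O)c(O)c1 | intermediate
11 | (triphenylphosphoranylidene)ketene | O=C=C=P(c1ccccc1)(c1ccccc1)c1ccccc1 | starting material
12 | (R)-marmin 6'-O-[(triphenylphosphoranylidene)acetate] (not isolated) | O=C(C=P(c1ccccc1)(c1ccccc1)c1ccccc1)O[C@H](CC/C(C)=C/COc1ccc2ccc(=O)oc2c1)C(C)(C)O | intermediate
13 | CNP0360403.1 | CC(C)=CCC/C(C)=C/COc1ccc(/C=C/C(=O)O[C@H](CC/C(C)=C/COc2ccc3ccc(=O)oc3c2)C(C)(C)O)c(O)c1 | target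

**Step count**
Total steps: 6. Longest linear sequence: 5 (steps 1, 2, 3, 4, 6).

**Three steps most likely to fail**

Step 2. The risks are:
- imperfect regiocontrol between the CH3 and CH2OH termini of the alkyne;
- β-hydroxide elimination from the alkenylcobalt to give an allene;
- chelation of cobalt by the vicinal diol of 2;
- simple protonation of the homoenolate.

The fallback sets out from 3 (with 2 as partner) and comes back at 4. It fixes the bond-forming site and the geometry before the coupling. Compound 3 is capped at oxygen with iBu2AlH and hydrozirconated with Cp2ZrHCl made from Cp2ZrCl2 and iBu2AlH in THF. Quenching with I2 gives (E)-3-iodobut-2-en-1-ol F1. F1 is then cross-coupled with the palladium homoenolate formed by ring opening of 2 (Pd(OAc)2, XPhos, Cs2CO3, toluene, 80 °C). This is a stereoretentive sp2–sp3 coupling and delivers 4.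

Step 6. The risks are:
- slow addition of the hindered, neopentyl-like secondary OH to 11;
- leftover 11 diverting 10 into auraptene;
- loss of any Z-olefin by lactonisation.

The fallback sets out from 7 and comes back at 13. The C–O bond is made by carbodiimide acylation instead. Compound 7 reacts with diethylphosphonoacetic acid (EDC·HCl, DMAP, CH2Cl2, 0 °C to rt) to give, selectively at the secondary OH, (R)-marmin 6'-O-(diethylphosphonoacetate) F5, which is isolated. A Masamune–Roush Horner–Wadsworth–Emmons reaction of F5 with 10 (LiCl, DBU 2.2 equiv, MeCN, rt) gives 13.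

Step 4. The risks are insufficient ee, because both ketone flanks are aliphatic and the free tertiary OH first forms a borate, and slow turnover at low temperature.

The fallback sets out from 6 and comes back at 7 by classical resolution.
- Compound 6 is reduced with NaBH4 in MeOH at 0 °C to racemic marmin F2.
- F2 is esterified at the secondary OH with (S)-2-methoxy-2-phenylacetic acid (EDC·HCl, DMAP, CH2Cl2, 0 °C).
- The two diastereomers are separated by chromatography or crystallisation. These are (R)-marmin 6'-O-[(S)-2-methoxy-2-phenylacetate] F3, which is kept, and (S)-marmin 6'-O-[(S)-2-methoxy-2-phenylacetate] F4, which is discarded.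
- F3 is cleaved with K2CO3 in MeOH, followed by mild acidification to re-close any opened lactone, to give 7.

**Further compounds**
F1 | step 2 | (E)-3-iodobut-2-en-1-ol | C/C(I)=C\CO
F2 | step 4 | racemic marmin | OC(CC/C(C)=C/COc1ccc2ccc(=O)oc2c1)C(C)(C)O
F3 | step 4 | (R)-marmin 6'-O-[(S)-2-methoxy-2-phenylacetate] | CO[C@@H](c1ccccc1)C(=O)O[C@H](CC/C(C)=C/COc1ccc2ccc(=O)oc2c1)C(C)(C)O
F4 | step 4 | (S)-marmin 6'-O-[(S)-2-methoxy-2-phenylacetate] | CO[C@@H](c1ccccc1)C(=O)O[C@@H](CC/C(C)=C/COc1ccc2ccc(=O)oc2c1)C(C)(C)O
F5 | step 6 | (R)-marmin 6'-O-(diethylphosphonoacetate) | CCOP(=O)(CC(=O)O[C@H](CC/C(C)=C/COc1ccc2ccc(=O)oc2c1)C(C)(C)O)OCC
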